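The whole route rests on cutting the O1–C8a aryl ether bond of ring C. C8a sits ortho to C4a, which carries the C4 ketone, whereas the oxygen-bearing carbons C5 and C7 are meta to it, so a fluorine at C8a is activated toward the C2 alkoxide. In one operation this displacement closes ring C while leaving the C2–O bond intact, so the (S) configuration installed earlier by asymmetric allylboration is retained. The precursor is an open-chain (S)-β-hydroxy ketone: ring A carries fluorine at C8a, MOM ethers at C5 and C7 and lavandulyl at C6; ring B is the tris-MOM triol. It is assembled from an ortho-lithiated fluoroarene and a β-silyloxy aldehyde.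

Key step: step 12

Assumption: (R)-lavandulol is bought as the single enantiomer; its stereocentre is never touched and is called (S) in the arylmethyl compounds only because the arylmethyl carbon ranks below the isopropenyl carbon.
Abbreviations: MOM = methoxymethyl; TES = triethylsilyl; lavandulyl = 5-methyl-2-(prop-1-en-2-yl)hex-4-en-1-yl; Ipc = isopinocampheyl; DMP = Dess–Martin periodinane; SPhos = 2-dicyclohexylphosphino-2′,6′-dimethoxybiphenyl.
Handling: compounds 11 to 18 carry a very electron-rich benzylic C–O bond and are kept away from acid (Et3N-washed silica).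

Step 1
Reactants: 1 5-fluororesorcinol
Product: 2 5-fluoro-2-iodobenzene-1,3-diol
Conditions: I2, NaHCO3, H2O, 0 °C → rt
Reagents that add atoms: iodine, II
Why: Electrophilic aromatic iodination under aqueous hydrogencarbonate goes to the carbon between the two hydroxyls, as with resorcinol itself, and fluorine (para to that carbon, ortho and inductively deactivating toward the other two) reinforces the choice, so the lavandulyl site is fixed by a C–I bond and not left to a competition between lithiation next to oxygen and next to fluorine.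

Step 2
Reactants: 2 5-fluoro-2-iodobenzene-1,3-diol
Product: 3 5-fluoro-2-iodo-1,3-bis(methoxymethoxy)benzene
Conditions: MOMCl, i-Pr2NEt, CH2Cl2, 0 °C → rt
Reagents that add atoms: chloromethyl methyl ether (MOMCl), COCCl
Why: Williamson-type O-alkylation of both phenols gives acetals that tolerate organozinc, organolithium and carbonate base and later direct the ortho-lithiation.

Step 3
Reactants: 4 (R)-lavandulol
Product: 5 (R)-lavandulyl iodide
Conditions: PPh3, I2, imidazole, CH2Cl2, 0 °C → rt, dark
Reagents that add atoms: iodine, II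
Why: Appel-type (Garegg–Samuelsson) iodination displaces the alkoxyphosphonium by SN2 at the primary carbon, so the neighbouring stereocentre is not involved.

Step 4
Reactants: 5 (R)-lavandulyl iodide; 3 5-fluoro-2-iodo-1,3-bis(methoxymethoxy)benzene
Product: 7 5-fluoro-1,3-bis(methoxymethoxy)-2-[(2S)-lavandulyl]benzene, via (R)-lavandulylzinc iodide 6 (not isolated)
Conditions: Zn dust (BrCH2CH2Br, TMSCl activation), LiCl, THF, 40 °C; then 3, Pd(OAc)2 (cat.), SPhos (cat.), THF, rt → 50 °C
Reagents that add atoms: none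
Why: Negishi sp3–sp2 cross-coupling, in which zinc inserts into the primary C–I bond and the bulky biarylphosphine should make reductive elimination from the hindered aryl(alkyl)palladium intermediate faster than β-hydride elimination; the stereocentre lies β to the metal and is never metallated.

Step 5
Reactants: 8 2,4,6-trihydroxybenzaldehyde
Product: 9 2,4,6-tris(methoxymethoxy)benzaldehyde
Conditions: NaH, MOMCl, DMF, 0 °C → rt
Reagents that add atoms: chloromethyl methyl ether (MOMCl), COCCl
Why: Exhaustive Williamson O-alkylation of the three phenoxides, the strong base being needed for the hydroxyls hydrogen-bonded to the aldehyde.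

Step 6
Reactants: 9 2,4,6-tris(methoxymethoxy)benzaldehyde
Product: 11 (1S)-1-[2,4,6-tris(methoxymethoxy)phenyl]but-3-en-1-ol, via diisopinocampheylborinate 10 (not isolated)
Conditions: (−)-Ipc2B(allyl) [(+)-α-pinene series, commercial solution in pentane], Et2O, −78 °C; then NaOH, H2O2, 0 °C → rt
Reagents that add atoms: B-allyldiisopinocampheylborane of the (+)-α-pinene series, C=CCB([C@@H]1C[C@@H]2C[C@@H](C2(C)C)[C@H]1C)[C@@H]1C[C@@H]2C[C@@H](C2(C)C)[C@H]1C
Why: Brown asymmetric allylboration through a chair six-membered transition state, in which the isopinocampheyl groups of the (+)-α-pinene series deliver allyl to the aldehyde face that gives the (S)-carbinol, as with benzaldehyde, under neutral conditions that cannot ionise the electron-rich benzylic alcohol.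

Step 7
Reactants: 11 (1S)-1-[2,4,6-tris(methoxymethoxy)phenyl]but-3-en-1-ol
Product: 12 triethyl{[(1S)-1-[2,4,6-tris(methoxymethoxy)phenyl]but-3-en-1-yl]oxy}silane
Conditions: TESCl, imidazole, DMAP (cat.), CH2Cl2, 0 °C → rt
Reagents that add atoms: chlorotriethylsilane (TESCl), CC[Si](Cl)(CC)CC
Why: Imidazole-promoted silylation masks the carbinol against the organolithium and the oxidant to come and can later be undone by buffered fluoride without acid.

Step 8
Reactants: 12 triethyl{[(1S)-1-[2,4,6-tris(methoxymethoxy)phenyl]but-3-en-1-yl]oxy}silane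
Product: 14 (3S)-3-[(triethylsilyl)oxy]-3-[2,4,6-tris(methoxymethoxy)phenyl]propanal, via diol 13 (not isolated)
Conditions: OsO4 (cat.), NaIO4, 2,6-lutidine, dioxane/H2O, rt
Reagents that add atoms: osmium tetroxide, O=[Os](=O)(=O)=O (catalytic oxygen carrier); sodium periodate, [Na+].[O-]I(=O)(=O)=O (terminal oxygen source)
Why: Lemieux–Johnson oxidation (catalytic dihydroxylation, then periodate glycol cleavage) acts on the only alkene present, the lutidine buffer protecting the silyl ether and the acetals, and the transient diol centre is destroyed in the cleavage.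

Step 9
Reactants: 7 5-fluoro-1,3-bis(methoxymethoxy)-2-[(2S)-lavandulyl]benzene; 14 (3S)-3-[(triethylsilyl)oxy]-3-[2,4,6-tris(methoxymethoxy)phenyl]propanal
Product: 16 (3S)-1-{6-fluoro-2,4-bis(methoxymethoxy)-3-[(2S)-lavandulyl]phenyl}-3-[(triethylsilyl)oxy]-3-[2,4,6-tris(methoxymethoxy)phenyl]propan-1-ol as both C1 epimers, via aryllithium 15 (not isolated)
Conditions: n-BuLi, THF, −78 °C; then 14, −78 °C; then H2O
Reagents that add atoms: none
Why: Directed ortho-lithiation at a ring C–H flanked by fluorine and a MOM ether (the two such positions are equivalent by symmetry, so only the 6-lavandulyl pattern can arise), then 1,2-addition to the aldehyde below the temperature at which an ortho-fluoroaryllithium loses LiF; the new carbinol centre is uncontrolled and is removed by the next oxidation.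

Step 10
Reactants: 16 (3S)-1-{6-fluoro-2,4-bis(methoxymethoxy)-3-[(2S)-lavandulyl]phenyl}-3-[(triethylsilyl)oxy]-3-[2,4,6-tris(methoxymethoxy)phenyl]propan-1-ol
Product: 17 (3S)-1-{6-fluoro-2,4-bis(methoxymethoxy)-3-[(2S)-lavandulyl]phenyl}-3-[(triethylsilyl)oxy]-3-[2,4,6-tris(methoxymethoxy)phenyl]propan-1-one
Conditions: DMP, NaHCO3, CH2Cl2, 0 °C → rt
Reagents that add atoms: none
Why: Dess–Martin oxidation converts the benzylic alcohol into the aryl ketone under buffered, near-neutral conditions that leave the alkenes, the acetals and the silyl ether alone.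

Step 11
Reactants: 17 (3S)-1-{6-fluoro-2,4-bis(methoxymethoxy)-3-[(2S)-lavandulyl]phenyl}-3-[(triethylsilyl)oxy]-3-[2,4,6-tris(methoxymethoxy)phenyl]propan-1-one
Product: 18 (3S)-1-{6-fluoro-2,4-bis(methoxymethoxy)-3-[(2S)-lavandulyl]phenyl}-3-hydroxy-3-[2,4,6-tris(methoxymethoxy)phenyl]propan-1-one
Conditions: TBAF, AcOH, THF, 0 °C
Reagents that add atoms: none
Why: Fluoride-mediated Si–O cleavage buffered with acetic acid protonates the freed alkoxide at once, so that it neither cyclises nor eliminates before the ring-closing conditions are chosen.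

Step 12
Reactants: 18 (3S)-1-{6-fluoro-2,4-bis(methoxymethoxy)-3-[(2S)-lavandulyl]phenyl}-3-hydroxy-3-[2,4,6-tris(methoxymethoxy)phenyl]propan-1-one
Product: 19 (2S)-5,7-bis(methoxymethoxy)-6-[(2S)-lavandulyl]-2-[2,4,6-tris(methoxymethoxy)phenyl]-2,3-dihydro-4H-chromen-4-one
Conditions: Cs2CO3, DMF, 0 °C → rt
Reagents that add atoms: none
Why: The alkoxide formed reversibly at C2 adds to C8a; in the resulting σ-adduct the negative charge is spread over C4a, C6 and C8 and drawn into the C4 carbonyl, and expulsion of fluoride restores the aromatic ring (addition–elimination SNAr). The closest known reaction type is the base-mediated cyclisation of β-hydroxy ortho-fluoroaryl ketones to chroman-4-ones. Ring C is closed in a 6-exo-trig sense, the oxygen attacking the arene carbon while the C8a–F bond that breaks lies outside the new ring. No stereocentre is created, and C2 keeps its (S) configuration because the C2–O bond is never broken, which sidesteps the ionisation that any activation of this oxygen would invite in a 2,4,6-trialkoxybenzylic carbinol. The step needs O-arylation to beat C3 deprotonation with loss of hydroxide (chalcone formation) and retro-aldol cleavage, and later reopening of ring C by base. The ortho carbonyl, fluoride as leaving group, the merely meta and inductively helpful C5 and C7 alkoxy groups, a weak base, low temperature and a prompt quench are what favour closure, while the single fluorine on ring A leaves no choice of site.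

Step 13
Reactants: 19 (2S)-5,7-bis(methoxymethoxy)-6-[(2S)-lavandulyl]-2-[2,4,6-tris(methoxymethoxy)phenyl]-2,3-dihydro-4H-chromen-4-one
Product: 20 (2S)-5,7-dihydroxy-6-[(2S)-lavandulyl]-2-(2,4,6-trihydroxyphenyl)-2,3-dihydro-4H-chromen-4-one
Conditions: HCl (3 M aq.), MeOH, 40 °C
Reagents that add atoms: none
Why: Acid-catalysed acetal exchange with methanol removes the five MOM groups as dimethoxymethane, and the mild temperature and short exposure are chosen so that the C2–O1 benzylic ether should not ionise and the lavandulyl alkenes should not add the neighbouring phenols.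

Compound list
1 | 5-fluororesorcinol (5-fluorobenzene-1,3-diol) | Oc1cc(O)cc(F)c1 | starting material
2 | 5-fluoro-2-iodobenzene-1,3-diol | Oc1cc(F)cc(O)c1I | intermediate
3 | 5-fluoro-2-iodo-1,3-bis(methoxymethoxy)benzene | COCOc1cc(F)cc(OCOC)c1I | intermediate
4 | (R)-lavandulol, (2R)-5-methyl-2-(prop-1-en-2-yl)hex-4-en-1-ol | C=C(C)[C@@H](CC=C(C)C)CO | starting material
5 | (R)-lavandulyl iodide, (2R)-1-iodo-5-methyl-2-(prop-1-en-2-yl)hex-4-ene | C=C(C)[C@@H](CC=C(C)C)CI | intermediate
6 | (R)-lavandulylzinc iodide (not isolated) | C=C(C)[C@@H](CC=C(C)C)C[Zn]I | intermediate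
7 | 5-fluoro-1,3-bis(methoxymethoxy)-2-[(2S)-5-methyl-2-(prop-1-en-2-yl)hex-4-en-1-yl]benzene | C=C(C)[C@@H](CC=C(C)C)Cc1c(OCOC)cc(F)cc1OCOC | intermediate
8 | 2,4,6-trihydroxybenzaldehyde | O=Cc1c(O)cc(O)cc1O | starting material
9 | 2,4,6-tris(methoxymethoxy)benzaldehyde | O=Cc1c(OCOC)cc(OCOC)cc1OCOC | intermediate
10 | (1S)-1-[2,4,6-tris(methoxymethoxy)phenyl]but-3-en-1-yl diisopinocampheylborinate (not isolated) | C=CC[C@H](OB([C@@H]1C[C@@H]2C[C@@H](C2(C)C)[C@H]1C)[C@@H]1C[C@@H]2C[C@@H](C2(C)C)[C@H]1C)c1c(OCOC)cc(OCOC)cc1OCOC | intermediate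
11 | (1S)-1-[2,4,6-tris(methoxymethoxy)phenyl]but-3-en-1-ol | C=CC[C@H](O)c1c(OCOC)cc(OCOC)cc1OCOC | intermediate
12 | triethyl{[(1S)-1-[2,4,6-tris(methoxymethoxy)phenyl]but-3-en-1-yl]oxy}silane | C=CC[C@H](O[Si](CC)(CC)CC)c1c(OCOC)cc(OCOC)cc1OCOC | intermediate
13 | (4S)-4-[(triethylsilyl)oxy]-4-[2,4,6-tris(methoxymethoxy)phenyl]butane-1,2-diol, both C2 epimers (not isolated) | OCC(O)C[C@H](O[Si](CC)(CC)CC)c1c(OCOC)cc(OCOC)cc1OCOC | intermediate
14 | (3S)-3-[(triethylsilyl)oxy]-3-[2,4,6-tris(methoxymethoxy)phenyl]propanal | O=CC[C@H](O[Si](CC)(CC)CC)c1c(OCOC)cc(OCOC)cc1OCOC | intermediate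
15 | {6-fluoro-2,4-bis(methoxymethoxy)-3-[(2S)-lavandulyl]phenyl}lithium (not isolated) | C=C(C)[C@@H](CC=C(C)C)Cc1c(OCOC)cc(F)c([Li])c1OCOC | intermediate
16 | (3S)-1-{6-fluoro-2,4-bis(methoxymethoxy)-3-[(2S)-lavandulyl]phenyl}-3-[(triethylsilyl)oxy]-3-[2,4,6-tris(methoxymethoxy)phenyl]propan-1-ol, both C1 epimers | C=C(C)[C@@H](CC=C(C)C)Cc1c(OCOC)cc(F)c(C(O)C[C@H](O[Si](CC)(CC)CC)c2c(OCOC)cc(OCOC)cc2OCOC)c1OCOC | intermediate
17 | (3S)-1-{6-fluoro-2,4-bis(methoxymethoxy)-3-[(2S)-lavandulyl]phenyl}-3-[(triethylsilyl)oxy]-3-[2,4,6-tris(methoxymethoxy)phenyl]propan-1-one | C=C(C)[C@@H](CC=C(C)C)Cc1c(OCOC)cc(F)c(C(=O)C[C@H](O[Si](CC)(CC)CC)c2c(OCOC)cc(OCOC)cc2OCOC)c1OCOC | intermediate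
18 | (3S)-1-{6-fluoro-2,4-bis(methoxymethoxy)-3-[(2S)-lavandulyl]phenyl}-3-hydroxy-3-[2,4,6-tris(methoxymethoxy)phenyl]propan-1-one | C=C(C)[C@@H](CC=C(C)C)Cc1c(OCOC)cc(F)c(C(=O)C[C@H](O)c2c(OCOC)cc(OCOC)cc2OCOC)c1OCOC | intermediate
19 | (2S)-5,7-bis(methoxymethoxy)-6-[(2S)-lavandulyl]-2-[2,4,6-tris(methoxymethoxy)phenyl]-2,3-dihydro-4H-chromen-4-one | C=C(C)[C@@H](CC=C(C)C)Cc1c(OCOC)cc2c(c1OCOC)C(=O)C[C@@H](c1c(OCOC)cc(OCOC)cc1OCOC)O2 | intermediate
20 | (2S)-5,7-dihydroxy-6-[(2S)-lavandulyl]-2-(2,4,6-trihydroxyphenyl)-2,3-dihydro-4H-chromen-4-one (CNP0107340.1) | C=C(C)[C@@H](CC=C(C)C)Cc1c(O)cc2c(c1O)C(=O)C[C@@H](c1c(O)cc(O)cc1O)O2 | target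

Total step count: 13.
Longest linear sequence: 9 steps (8 to 20 through steps 5 to 13).

Steps most likely to fail

Step 12. Deprotonation at C3 with loss of the C2 oxygen (dehydration to a chalcone) or retro-aldol cleavage of the aldolate may outrun attack at C8a, and the closed ring may reopen under base and scramble C2. The fallback leaves 18 and returns at 19 by closing ring C at the O1–C2 bond through oxa-Michael addition. Compound 18 is dehydrated on purpose (PPTS, toluene, 60 °C) to (E)-2′-fluorochalcone F1. The ketone-activated fluoride is then exchanged for hydroxyl with 2-(methylsulfonyl)ethanol and NaH in DMF, by way of aryl 2-(methylsulfonyl)ethyl ether F2, which loses methyl vinyl sulfone in the flask to give 2′-hydroxychalcone F3. NaOAc in refluxing EtOH cyclises F3 to 19 together with C2-epimeric flavanone F4. Because the lavandulyl centre is fixed, 19 and F4 are diastereomers; they would be separated by preparative HPLC and F4 returned to the equilibration.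

Step 13. Protonation at the C4 carbonyl may ionise the C2–O1 bond of the very electron-rich benzylic ether (epimerisation at C2 or ring opening with capture by methanol). The acid may also add the C5 and C7 phenols to the lavandulyl alkenes or shift the isopropenyl double bond into conjugation. The fallback leaves 19 and returns at 20 without any protic acid. TMSOTf and 2,2′-bipyridyl in CH2Cl2 at 0 °C exchange each aryl MOM ether for a trimethylsilyl ether to give penta(trimethylsilyl) ether F5. Stirring F5 with water in THF at rt then hydrolyses the aryl silyl ethers to 20.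

Step 4. β-Hydride elimination from the alkylpalladium intermediate (the β-hydrogen is tertiary and allylic) or slow coupling at the doubly ortho-substituted iodide may starve the cross-coupling. The fallback leaves 3 and returns at 7 with the polarity reversed. Iodine–lithium exchange of 3 (t-BuLi, 2 equiv, THF, −78 °C) gives aryllithium F6, which carries no fluorine ortho to lithium and may therefore be warmed. F6 is alkylated by SN2 with lavandulyl iodide 5 (THF/DMPU, −78 °C → rt) to give 7.

Further compounds
F1 | step 12 | (2E)-1-{6-fluoro-2,4-bis(methoxymethoxy)-3-[(2S)-lavandulyl]phenyl}-3-[2,4,6-tris(methoxymethoxy)phenyl]prop-2-en-1-one | C=C(C)[C@@H](CC=C(C)C)Cc1c(OCOC)cc(F)c(C(=O)/C=C/c2c(OCOC)cc(OCOC)cc2OCOC)c1OCOC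
F2 | step 12 | (2E)-1-{2,4-bis(methoxymethoxy)-3-[(2S)-lavandulyl]-6-[2-(methylsulfonyl)ethoxy]phenyl}-3-[2,4,6-tris(methoxymethoxy)phenyl]prop-2-en-1-one | C=C(C)[C@@H](CC=C(C)C)Cc1c(OCOC)cc(OCCS(C)(=O)=O)c(C(=O)/C=C/c2c(OCOC)cc(OCOC)cc2OCOC)c1OCOC
F3 | step 12 | (2E)-1-{6-hydroxy-2,4-bis(methoxymethoxy)-3-[(2S)-lavandulyl]phenyl}-3-[2,4,6-tris(methoxymethoxy)phenyl]prop-2-en-1-one | C=C(C)[C@@H](CC=C(C)C)Cc1c(OCOC)cc(O)c(C(=O)/C=C/c2c(OCOC)cc(OCOC)cc2OCOC)c1OCOC
F4 | step 12 | (2R)-5,7-bis(methoxymethoxy)-6-[(2S)-lavandulyl]-2-[2,4,6-tris(methoxymethoxy)phenyl]-2,3-dihydro-4H-chromen-4-one | C=C(C)[C@@H](CC=C(C)C)Cc1c(OCOC)cc2c(c1OCOC)C(=O)C[C@H](c1c(OCOC)cc(OCOC)cc1OCOC)O2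
F5 | step 13 | (2S)-6-[(2S)-lavandulyl]-5,7-bis[(trimethylsilyl)oxy]-2-{2,4,6-tris[(trimethylsilyl)oxy]phenyl}-2,3-dihydro-4H-chromen-4-one | C=C(C)[C@@H](CC=C(C)C)Cc1c(O[Si](C)(C)C)cc2c(c1O[Si](C)(C)C)C(=O)C[C@@H](c1c(O[Si](C)(C)C)cc(O[Si](C)(C)C)cc1O[Si](C)(C)C)O2
F6 | step 4 | [4-fluoro-2,6-bis(methoxymethoxy)phenyl]lithium | [Li]c1c(OCOC)cc(F)cc1OCOC
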